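All runs stem from a simulated flask for an exercise, and the scatter is random.

The question is what cutting L to 0.500 of the G charge earns in Q at 3.0 min. Here is the quick number, with amounts as fractions of the G charge.

| flask | G | X | L | remark | time | volume of the second phase over the first |
|---|---|---|---|---|---|---|
| Tuesday's | 1 M | 1.8 M | 0.70 M | run made earlier |  |  |
| Monday's | 1 M | 1.8 M | 1.1 M | run made earlier |  |  |
| flask | 1.0 M | 1.80 M | 0.500 M |  | 3.0 min | 1.0 |

- Tuesday's (time / min: Q / %, G / %): 0.250: 13, 78; 0.417: 27, 57; 0.833: 50, 30; 1.50: 68, 8; 3.00: 75, 3
- Monday's (time / min: Q / %, G / %): 0.250: 11, 72; 0.833: 48, 27; 1.33: 63, 9; 2.00: 69, 3; 3.00: 71, 2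

(standard deviation of a reading: 1.5 percentage points)

- in the second phase: X; everything else is in the first
- charges count per volume of the first phase; a concentration in a rate is the amount of a species over the volume of its own phase; every rate counts per litre of the first phase
- what was read earlier has a scatter of 1.5 percentage points, one standard deviation
- the earlier runs hold the two phases in the same ratio of volumes as the flask asked about

* amount of Q at 3.0 min, in percent of the G charged
* part of the G charged that has reacted at 3.0 min

1. At 3.00 min, Tuesday's run holds Q 75% and G 3%, so its deficit (mass-balance gap) is 22.0%.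
2. Monday's run, with more L, holds Q 71% and G 2%, so its deficit is larger, 27.0%.
3. Extra deficit over extra L gives 0.125: this is the toll, the fraction of G lost at that time per unit of L charged. Each deficit rests on two readings with a scatter of 1.5 percentage points, so the toll is loose.
4. Run back to no L, the line leaves a base deficit of 13.2%, and forward to the new flask it gives 19.5%.
5. With G left as on Tuesday, this reckoning puts Q in the flask near 77.5%.
6. The hunch is a shade lower: the forecast says Q 77% and 97.5% reacted, reading “a side channel that grows with L”.

The flask gives Q 80.3% with 99.4% of G reacted, and this scheme runs in it: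

    J ⇌ X, rate k1*([J] - [X]/K1) per volume of the first phase (partition coefficient = 0.690, kL = 0.830 /min)
    G + J → Q (k = 3.40 /M/min)
    G + L → Z (k = 0.380 /M/min)
    2 G → E (k = 0.0910 /M/min)
    J ⇌ D (K = 1.30, k = 0.0930 /min)

That is a deficit of 19.1% in the flask against the toll's 19.5%. For the neighbour flask with L at 0.200 of the G charge, the toll reckons 15.8%, and that neighbour shows 13.0%, with Q 86.0%. At 3.00 min, Z holds 11.8% in the flask and 5.02% in the neighbour flask. Two things together hold the flask's Q down: striking G + L into Z out lifts it from 80.3% to 90.2%, and making the passage of X into J fast lifts it to 90.5%.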